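Ring positions follow the 1-aryltetralin numbering: C1 bears the aryl group, C2 and C3 the CH2OH groups, C4 is the ring CH2, and ring A is C4a, C5–C8, C8a. Compound numbers are those of the steps and the compound list.

## Analysis of the target

Target 17 is a 1-aryltetralin cyclolignan. Ring A is fused to the saturated ring B (C1–C4); C1 carries a 4-hydroxy-3-methoxyphenyl group, C2 and C3 each carry CH2OH, C4 is CH2, and ring A bears OMe at C6 and OH at C7 and C8, leaving C5–H as its only free position. The three stereocentres are contiguous and (1S,2R,3R): the aryl group is trans to the C2 substituent, and the C2 and C3 substituents are trans to each other. C1 is doubly benzylic and cannot be corrected once set, whereas C2 and C3 can be epimerised only while they carry carbonyl groups. The sensitive parts are the 6-methoxy-7,8-diol (a catechol that oxidises readily to an ortho-quinone), the para-hydroxyphenyl group on C1 (oxidation gives a quinone methide at C1) and the 1,4-diol, which can close to a tetrahydrofuran in strong acid. The difficulty lies in a penta-substituted ring A whose C8 oxygen sits next to C1, in telling three phenolic oxygens from two methyl ethers, and in setting three adjacent centres in one absolute sense with no existing stereocentre to lean on. The strategy rests on ring B: seen from ring A it is a cyclohexene annulated across C4a–C8a whose C2 and C3 carry a trans pair of carboxyl-level carbons. That is the pattern left by a fumarate that has added across the exocyclic carbons C1 and C4 of a ring A ortho-quinodimethane.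

## Retrosynthetic reasoning

**17 to 16 (protecting-group C–O bonds).** The three phenols are released last. The catechol of ring A and the para-hydroxyphenyl unit are then never exposed to base, fluoride, hydride or organometallics. The forward step must cleave an aryl benzyl ether and a diphenylmethylene ketal, both benzylic C–O bonds, by neutral hydrogenolysis, and leave the C1–aryl bonds alone.

**16 to 15 (oxidation level at C2 and C3).** Both CH2OH groups are taken back to ester carbons. This turns C2–C3 into the remnant of an electron-poor alkene and places a removable chiral auxiliary on each carboxyl group. The forward reaction is a hydride reduction of two hindered esters that must not disturb C2 or C3.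

**15 to 12 and 13 through 14 (C1–C2 and C3–C4).** These two bonds join the benzylic carbons of ring A to the C2–C3 unit. Cutting both removes ring B and all three stereocentres in one operation and leaves a symmetrical dienophile, so there is no regiochemical question. Cutting C1–C8a or C4–C4a instead would require an arene substitution that must choose between ring positions and between two electron-rich rings. Diene 14 cannot be stored, so it is traced back to 12, which carries a silyl group on C4 and an acyloxy leaving group on C1. The forward step must generate 14 at low temperature with the aryl group outward, and 13 must add through its Re,Re face with the C2 ester exo.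

**12 to 11 (acyl C–O bond).** The leaving group is installed last, because a benzhydryl ester flanked by para-alkoxy groups on both rings ionises easily. The forward acylation must be basic and free of Lewis acids.

**11 to 7 and 9 through 10 (C1–C1′).** The aldehyde carbon of 1 is kept throughout as the future C1, so the pendant ring is added as a nucleophile in one convergent step. A magnesium reagent is chosen so that the alkoxide formed next to the benzylic silane is not basic enough to trigger silyl migration from carbon to oxygen.

**7 to 6 (C4–C4a).** The silylmethyl group is attached by cross-coupling at an aryl iodide. Direct alkylation of aryllithium 4 with a silylmethyl halide is not relied on, because aryllithiums tend to exchange halogen for metal with primary iodides instead of substituting them. The forward coupling must tolerate the free aldehyde.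

**6 to 2 through 3, 4 and 5 (C4a–I).** Electrophilic halogenation of 2 would go to the position beside the methoxy group, so the formyl group is used as the handle. It is masked in the flask as a chelating α-amino alkoxide that directs lithiation to its only free ortho position, and the aryllithium is iodinated.

**2 to 1 (ketal C–O bonds).** The two adjacent phenols are tied into a diphenylmethylene ketal and not converted into benzyl ethers. The ketal has no C–H next to oxygen for butyllithium to remove (no Wittig rearrangement), it holds the future C8 oxygen back from C1, where crowding would otherwise weaken the exo preference in the cycloaddition, and it leaves in the same hydrogenolysis as the benzyl ether of the pendant ring.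

**9 to 8 (benzyl C–O bond).** The pendant phenol is masked as its benzyl ether before the Grignard reagent is made.

## Alternatives that were turned down

**Alternative 1:** Disconnection of C2–C3 and C1–C8a, the biogenetic one, with the two cinnamate halves held on an anti-pentane-2,4-diol tether of the enantiomeric series that gives the target configuration at C1 and C2. In the forward key step FeCl3 (trivalent iron) in aqueous acetone oxidises both free phenols of the tethered bis-cinnamate A1. The two carbons α to the carbonyls couple, ring A attacks the quinone methide carbon of the guaiacyl half through C8a, and the second quinone methide tautomerises to give the dihydronaphthalene dilactone A2.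
- For: two skeletal bonds from two simple cinnamic acids, no organometallic chemistry, and no prior substitution of ring A at C4a or C8a. On that point it is more economical than steps 2 and 3 of the chosen route.
- Against: the ring A half is a pyrogallol-type phenol that over-oxidises even with one oxygen masked as a pivalate. Phenoxyl radicals can also couple through oxygen or ring carbons. A nine-membered ring has to form. A2 still has a C3=C4 double bond, so C3 is not set and needs a later face-selective reduction and probably an epimerisation, followed by removal of the pivalate.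
- Comparison: the chosen route forms each new bond at a carbon functionalised for that purpose, sets C1, C2 and C3 in one event at the correct oxidation level, and never puts an oxidant near the electron-rich rings.

**Alternative 2:** Disconnection of C1–C2 only. In the forward key step a diarylprolinol silyl ether and benzoic acid convert the hydroxybenzhydrol aldehyde A3 into a para-quinone methide at C1 and an enamine at C2, which closes ring B to give the aldehyde A4.
- For: the absolute configuration at C1 and C2 comes from a catalyst, and this is likely to be more selective than a menthyl fumarate can be without a Lewis acid. On face control this alternative is the stronger one.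
- Against: C3 must be built into the side chain of A3 as a single enantiomer in a separate asymmetric step, and the catalyst must match it. Ring A still needs two ortho carbon substituents, as 7 does, but one of them is a four-carbon functionalised chain. The key step forms one bond and at most two stereocentres, and the nucleophile must reach the carbon crowded by the C8 benzyloxy group.
- Comparison: the chosen route makes two bonds and three stereocentres from components that each take at most five steps, and its covalent auxiliary makes every stereoisomeric by-product a separable diastereomer.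

**Alternative 3:** Disconnection of C4–C4a. In the forward key step CF3SO3H in (CF3)2CHOH activates the methylene succinate A5, ring A attacks the terminal methylene carbon through C4a (para to the free C7 phenol, the pendant ring being deactivated as its tosylate), and tautomerisation of the enol sets C3 to give the diester A6.
- For: ring A needs no substituent at C4a beforehand. This is the one point on which it clearly beats the chosen route, which spends steps 2 and 3 on that carbon. The acyclic precursor comes from ordinary carbonyl chemistry.
- Against: the stereochemical burden moves to A5. C1, which carries two electronically similar aryl groups, and C2 must be defined before the key step, and there is no short way to do this. C3 arises by protonation of an enol, so the all-trans isomer may be reached only by equilibration. A superacid is hard on a benzyl ether beside a free phenol, and three different phenol protecting states have to be installed and removed.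
- Comparison: the chosen key step runs near neutrality at room temperature and fixes the absolute configuration in the same step that closes ring B.

Key step: step 7

Assumption: without a Lewis acid the menthyl esters of 13 are taken to give only a modest preference between the two fumarate faces, of a sense that cannot be predicted with confidence. The route is written for the Re,Re-face adduct 15, and the other adducts are treated as separable diastereomers.

## Route

Step 1
Reactants: 1 2,3-dihydroxy-4-methoxybenzaldehyde
Product: 2 7-methoxy-2,2-diphenyl-1,3-benzodioxole-4-carbaldehyde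
Conditions: Ph2CCl2, K2CO3, MeCN, 25 to 60 °C
Reagents that add atoms: dichlorodiphenylmethane, ClC(Cl)(c1ccccc1)c1ccccc1
Why: Cyclic ketal formation by double O-alkylation of a catechol with a gem-dichloride: one phenoxide displaces chloride through the stabilised chlorodiphenylmethyl cation and the neighbouring phenol closes the five-membered ring. The ketal is inert to organolithium, hydride and fluoride reagents and is removable by hydrogenolysis.

Step 2
Reactants: 2 7-methoxy-2,2-diphenyl-1,3-benzodioxole-4-carbaldehyde
Product: 6 5-iodo-7-methoxy-2,2-diphenyl-1,3-benzodioxole-4-carbaldehyde, via lithium α-amino alkoxide 3 (not isolated), via ortho-lithiated α-amino alkoxide 4 (not isolated), via iodinated α-amino alkoxide 5 (not isolated)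
Conditions: LiN(Me)CH2CH2NMe2 (from MeNHCH2CH2NMe2, n-BuLi), THF, −20 °C; n-BuLi, −20 °C; I2, THF, −78 °C to rt; H2O, aq. Na2S2O3
Reagents that add atoms: iodine, II
Why: α-Amino alkoxide-directed ortho-lithiation followed by iodination: the lithium amide adds to the aldehyde and the dimethylaminoethyl arm of the resulting alkoxide holds n-BuLi at the only free ortho C–H (the future C4a), so that it is metalated in preference to the C–H beside the methoxy group. The ketal oxygens have no free ortho position on ring A, iodine traps the aryllithium, and water collapses the hemiaminal back to the aldehyde.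

Step 3
Reactants: 6 5-iodo-7-methoxy-2,2-diphenyl-1,3-benzodioxole-4-carbaldehyde
Product: 7 7-methoxy-2,2-diphenyl-5-[(trimethylsilyl)methyl]-1,3-benzodioxole-4-carbaldehyde
Conditions: Me3SiCH2ZnCl (from Me3SiCH2Li, ZnCl2, THF, 0 °C), Pd(OAc)2 (cat.), SPhos (cat.), THF, 25 to 50 °C
Reagents that add atoms: [(trimethylsilyl)methyl]zinc chloride, C[Si](C)(C)C[Zn]Cl
Why: Negishi coupling: oxidative addition is fast at an aryl iodide next to a formyl group and the silylmethyl group has no β-hydrogen. An organozinc chloride free of magnesium salts should not add to the hindered, electron-rich aldehyde.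

Step 4
Reactants: 8 4-bromo-2-methoxyphenol
Product: 9 1-(benzyloxy)-4-bromo-2-methoxybenzene
Conditions: BnBr, K2CO3, DMF, rt
Reagents that add atoms: benzyl bromide, BrCc1ccccc1
Why: Williamson ether synthesis on a phenoxide; the benzyl ether survives Grignard formation, fluoride and hydride and leaves in the final hydrogenolysis.

Step 5
Reactants: 7 7-methoxy-2,2-diphenyl-5-[(trimethylsilyl)methyl]-1,3-benzodioxole-4-carbaldehyde; 9 1-(benzyloxy)-4-bromo-2-methoxybenzene
Product: 11 rac-[4-(benzyloxy)-3-methoxyphenyl]{7-methoxy-2,2-diphenyl-5-[(trimethylsilyl)methyl]-1,3-benzodioxol-4-yl}methanol, via arylmagnesium bromide 10 (not isolated)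
Conditions: 9, Mg, THF, 40 °C; then 7, THF, −20 to 0 °C; H2O
Reagents that add atoms: none
Why: Grignard addition of an aryl nucleophile to an aldehyde forms the C1–C1′ bond; the magnesium alkoxide is too weakly basic to move the neighbouring silyl group from carbon to oxygen (Brook-type migration). The carbinol centre is racemic, which does not matter because it becomes sp2 again in step 7.

Step 6
Reactants: 11 rac-[4-(benzyloxy)-3-methoxyphenyl]{7-methoxy-2,2-diphenyl-5-[(trimethylsilyl)methyl]-1,3-benzodioxol-4-yl}methanol
Product: 12 rac-[4-(benzyloxy)-3-methoxyphenyl]{7-methoxy-2,2-diphenyl-5-[(trimethylsilyl)methyl]-1,3-benzodioxol-4-yl}methyl acetate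
Conditions: Ac2O, Et3N, DMAP (cat.), CH2Cl2, 0 °C; aq. NaHCO3; used at once, no chromatography on acidic silica
Reagents that add atoms: acetic anhydride, CC(=O)OC(C)=O
Why: DMAP-catalysed acylation of a secondary alcohol under basic conditions free of Lewis acids, so that the easily ionised benzhydryl acetate is not pushed towards premature loss of acetate.

Step 7
Reactants: 12 rac-[4-(benzyloxy)-3-methoxyphenyl]{7-methoxy-2,2-diphenyl-5-[(trimethylsilyl)methyl]-1,3-benzodioxol-4-yl}methyl acetate; 13 di-(−)-menthyl fumarate
Product: 15 di-(−)-menthyl (1S,2R,3R)-1-[4-(benzyloxy)-3-methoxyphenyl]-6-methoxy-7,8-(diphenylmethylenedioxy)-1,2,3,4-tetrahydronaphthalene-2,3-dicarboxylate, via ortho-quinodimethane 14 (not isolated)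
Conditions: 13 (3 equiv), Bu4NF (1 M in THF, added slowly), MeCN, 0 °C to rt; chromatography
Reagents that add atoms: none
Why: Fluoride attacks silicon in 12 and the developing benzylic carbanion expels acetate across ring A (1,4-elimination, helped by the ease with which this alkoxy-stabilised benzhydryl centre releases its leaving group), giving ortho-quinodimethane 14 with the aryl group turned outward, away from the exocyclic methylene. The closest known reaction type is the fluoride-induced 1,4-elimination of ortho-(silylmethyl)benzyl ammonium salts and esters with Diels–Alder trapping of the ortho-quinodimethane by fumarates. Ring B closes by a concerted suprafacial intermolecular [4+2] cycloaddition of the diene C1=C8a–C4a=C4 with the fumarate double bond, which forms C1–C2 and C3–C4 and restores the aromaticity of ring A, so the addition should be fast at or below room temperature. The trans relationship of C2 and C3 is a stereospecific copy of the E geometry of 13. The relationship of C1 and C2 is set by the endo or exo placement of the esters: one ester must be endo, and placing the C3 ester endo beside the unsubstituted C4 terminus leaves the C2 ester exo and trans to the outward aryl group, which is twisted by the C8 oxygen and obstructs an endo ester at C2; tying that oxygen back in the ketal keeps this crowding small. The absolute configuration (1S,2R,3R) follows from addition to the Re,Re face of 13; the menthyl esters make the two faces diastereotopic, but without a Lewis acid their bias should be modest, so the step relies on the adducts being diastereomers that chromatography or crystallisation can separate. The step therefore needs exo placement of the C2 ester and one fumarate face; the first is secured by the diene geometry and the tied-back C8 oxygen, the second by the covalent auxiliary together with the separation.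

Step 8
Reactants: 15 di-(−)-menthyl (1S,2R,3R)-1-[4-(benzyloxy)-3-methoxyphenyl]-6-methoxy-7,8-(diphenylmethylenedioxy)-1,2,3,4-tetrahydronaphthalene-2,3-dicarboxylate
Product: 16 {(1S,2R,3R)-1-[4-(benzyloxy)-3-methoxyphenyl]-6-methoxy-7,8-(diphenylmethylenedioxy)-1,2,3,4-tetrahydronaphthalene-2,3-diyl}dimethanol
Conditions: LiAlH4, THF, 0 °C to reflux; then H2O
Reagents that add atoms: none
Why: Hydride reduction of both esters to primary alcohols; reduction is faster than enolisation, so C2 and C3 keep their configuration. The ketal and the benzyl ether are inert and the auxiliary alcohol can be recovered.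

Step 9
Reactants: 16 {(1S,2R,3R)-1-[4-(benzyloxy)-3-methoxyphenyl]-6-methoxy-7,8-(diphenylmethylenedioxy)-1,2,3,4-tetrahydronaphthalene-2,3-diyl}dimethanol
Product: 17 (1S,2R,3R)-1-(4-hydroxy-3-methoxyphenyl)-2,3-bis(hydroxymethyl)-6-methoxy-1,2,3,4-tetrahydronaphthalene-7,8-diol
Conditions: H2 (1 atm), Pd/C, THF–MeOH, rt; work-up under argon
Reagents that add atoms: none
Why: Catalytic hydrogenolysis cleaves the benzylic C–O bonds of the aryl benzyl ether and of the diphenylmethylene ketal while the C–C bonds at C1 are untouched. The neutral, non-oxidising conditions protect the catechol from oxidation and the 1,4-diol from cyclisation.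

## Compound list

1 | 2,3-dihydroxy-4-methoxybenzaldehyde | COc1ccc(C=O)c(O)c1O | starting material
2 | 7-methoxy-2,2-diphenyl-1,3-benzodioxole-4-carbaldehyde | COc1ccc(C=O)c2OC(c3ccccc3)(c3ccccc3)Oc12 | intermediate
3 | lithium {[2-(dimethylamino)ethyl](methyl)amino}(7-methoxy-2,2-diphenyl-1,3-benzodioxol-4-yl)methanolate, racemic | COc1ccc(C(O[Li])N(C)CCN(C)C)c2OC(c3ccccc3)(c3ccccc3)Oc12 | intermediate
4 | 5-lithio derivative of 3, racemic | COc1cc([Li])c(C(O[Li])N(C)CCN(C)C)c2OC(c3ccccc3)(c3ccccc3)Oc12 | intermediate
5 | 5-iodo derivative of 3, racemic | COc1cc(I)c(C(O[Li])N(C)CCN(C)C)c2OC(c3ccccc3)(c3ccccc3)Oc12 | intermediate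
6 | 5-iodo-7-methoxy-2,2-diphenyl-1,3-benzodioxole-4-carbaldehyde | COc1cc(I)c(C=O)c2OC(c3ccccc3)(c3ccccc3)Oc12 | intermediate
7 | 7-methoxy-2,2-diphenyl-5-[(trimethylsilyl)methyl]-1,3-benzodioxole-4-carbaldehyde | COc1cc(C[Si](C)(C)C)c(C=O)c2OC(c3ccccc3)(c3ccccc3)Oc12 | intermediate
8 | 4-bromo-2-methoxyphenol | COc1cc(Br)ccc1O | starting material
9 | 1-(benzyloxy)-4-bromo-2-methoxybenzene | COc1cc(Br)ccc1OCc1ccccc1 | intermediate
10 | [4-(benzyloxy)-3-methoxyphenyl]magnesium bromide | COc1cc([Mg]Br)ccc1OCc1ccccc1 | intermediate
11 | rac-[4-(benzyloxy)-3-methoxyphenyl]{7-methoxy-2,2-diphenyl-5-[(trimethylsilyl)methyl]-1,3-benzodioxol-4-yl}methanol | COc1cc(C(O)c2c(C[Si](C)(C)C)cc(OC)c3OC(c4ccccc4)(c4ccccc4)Oc23)ccc1OCc1ccccc1 | intermediate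
12 | rac-[4-(benzyloxy)-3-methoxyphenyl]{7-methoxy-2,2-diphenyl-5-[(trimethylsilyl)methyl]-1,3-benzodioxol-4-yl}methyl acetate | COc1cc(C(OC(C)=O)c2c(C[Si](C)(C)C)cc(OC)c3OC(c4ccccc4)(c4ccccc4)Oc23)ccc1OCc1ccccc1 | intermediate
13 | di-(−)-menthyl fumarate, bis[(1R,2S,5R)-5-methyl-2-(propan-2-yl)cyclohexyl] (2E)-but-2-enedioate | CC(C)[C@@H]1CC[C@@H](C)C[C@H]1OC(=O)/C=C/C(=O)O[C@@H]1C[C@H](C)CC[C@H]1C(C)C | starting material
14 | (4Z)-4-{[4-(benzyloxy)-3-methoxyphenyl]methylidene}-7-methoxy-5-methylidene-2,2-diphenyl-4,5-dihydro-1,3-benzodioxole (aryl group on the side of the ring oxygen, away from the methylidene group) | C=C1C=C(OC)C2=C(OC(c3ccccc3)(c3ccccc3)O2)/C1=C\c1ccc(OCc2ccccc2)c(OC)c1 | intermediate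
15 | di-(−)-menthyl (1S,2R,3R)-1-[4-(benzyloxy)-3-methoxyphenyl]-6-methoxy-7,8-(diphenylmethylenedioxy)-1,2,3,4-tetrahydronaphthalene-2,3-dicarboxylate | COc1cc([C@H]2c3c(cc(OC)c4OC(c5ccccc5)(c5ccccc5)Oc34)C[C@@H](C(=O)O[C@@H]3C[C@H](C)CC[C@H]3C(C)C)[C@@H]2C(=O)O[C@@H]2C[C@H](C)CC[C@H]2C(C)C)ccc1OCc1ccccc1 | intermediate
16 | {(1S,2R,3R)-1-[4-(benzyloxy)-3-methoxyphenyl]-6-methoxy-7,8-(diphenylmethylenedioxy)-1,2,3,4-tetrahydronaphthalene-2,3-diyl}dimethanol | COc1cc([C@H]2c3c(cc(OC)c4OC(c5ccccc5)(c5ccccc5)Oc34)C[C@@H](CO)[C@@H]2CO)ccc1OCc1ccccc1 | intermediate
17 | (1S,2R,3R)-1-(4-hydroxy-3-methoxyphenyl)-2,3-bis(hydroxymethyl)-6-methoxy-1,2,3,4-tetrahydronaphthalene-7,8-diol | COc1cc([C@H]2c3c(cc(OC)c(O)c3O)C[C@@H](CO)[C@@H]2CO)ccc1O | target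

## Step count and risk

Total step count: 9. Longest linear sequence: 8 steps (steps 1, 2, 3, 5, 6, 7, 8 and 9 from 1). Step 4 is a one-step side branch from 8 that joins at step 5.

**Step 7 (key step).** Most likely to go wrong:
- poor facial selectivity, because no Lewis acid can be present alongside fluoride to fix the conformation of the enoate units, so the menthyl groups shield one face only weakly;
- loss of the exo preference of the C2 ester;
- self-condensation of 14, or protodesilylation of 12 by wet fluoride before the acetate leaves.

Fallback: the stereochemistry is corrected after the cycloaddition instead of being demanded from it. Of the four possible adducts the two with (1S) configuration are both usable, since C1 is the only centre that cannot be changed later. Setting out from 12 and 13, the 1,2-cis adduct of the Si,Si face, di-(−)-menthyl (1S,2S,3S)-1-[4-(benzyloxy)-3-methoxyphenyl]-6-methoxy-7,8-(diphenylmethylenedioxy)-1,2,3,4-tetrahydronaphthalene-2,3-dicarboxylate F1, is collected beside 15 and treated with KOtBu in t-BuOH–THF. Enolisation at C2 gives the (1S,2R,3S) diester F2, and enolisation at C3 should then drain it into the all-trans isomer, so this material returns to the route at 15. If the (1R) series dominates, the same sequence is run from 12 with the enantiomeric dienophile di-(+)-menthyl fumarate F3. Its Re,Re-face exo adduct, the di-(+)-menthyl (1S,2R,3R) diester F4, is reduced with LiAlH4 and returns to the route at 16.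

**Step 2.** Most likely to go wrong: metalation beside the methoxy group instead of beside the masked formyl group, or slow metalation that lets n-BuLi attack the phenyl rings of the ketal during the long exposure. Fallback: an isolated directing group and a shorter, colder metalation. Setting out from 2, condensation with MeNHCH2CH2NHMe (toluene, reflux, azeotropic removal of water) gives 2-(7-methoxy-2,2-diphenyl-1,3-benzodioxol-4-yl)-1,3-dimethylimidazolidine F5. s-BuLi and TMEDA in Et2O at −78 °C give the ortho-lithiated imidazolidine F6, iodine gives the iodo imidazolidine F7, and brief treatment with dilute aqueous HCl in THF at rt hydrolyses the aminal and returns to the route at 6.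

**Step 3.** Most likely to go wrong: addition of the zinc reagent to the aldehyde (followed by Peterson-type elimination), or slow transmetalation at the hindered palladium centre. Fallback: mask the aldehyde and use the more reactive magnesium reagent. Setting out from 6, ethylene glycol and PPTS in toluene (reflux, azeotropic removal of water) give 4-(1,3-dioxolan-2-yl)-5-iodo-7-methoxy-2,2-diphenyl-1,3-benzodioxole F8. Kumada coupling with Me3SiCH2MgCl and NiCl2(dppp) in THF gives the silylmethyl dioxolane F9, and PPTS in acetone–H2O releases the aldehyde and returns to the route at 7.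

**Step 6.** Most likely to go wrong: ionisation of the benzhydryl acetate during its formation or work-up, followed by desilylation to 14 with no dienophile present, or hydrolysis back to 11. Fallback: 12 is not isolated. Setting out from 11, the alcohol is acetylated in MeCN (Ac2O, Et3N, DMAP) with 13 already in the flask, and Bu4NF is then added to the same solution, so that any 14 formed early is trapped at once. The sequence returns to the route at 15 and makes no new compound (F0).

**Step 9.** Most likely to go wrong: incomplete hydrogenolysis of the diphenylmethylene ketal after the benzyl ether has gone, or air oxidation of the freed catechol. Fallback: split the deprotection. Setting out from 16, hydrogenolysis is stopped at the debenzylated ketal {(1S,2R,3R)-1-(4-hydroxy-3-methoxyphenyl)-6-methoxy-7,8-(diphenylmethylenedioxy)-1,2,3,4-tetrahydronaphthalene-2,3-diyl}dimethanol F10. The ketal is then hydrolysed with 2 M HCl in degassed MeOH–THF at 40 °C, which returns to the route at 17.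

## Further compounds

F1 | step 7 | di-(−)-menthyl (1S,2S,3S)-1-[4-(benzyloxy)-3-methoxyphenyl]-6-methoxy-7,8-(diphenylmethylenedioxy)-1,2,3,4-tetrahydronaphthalene-2,3-dicarboxylate | COc1cc([C@H]2c3c(cc(OC)c4OC(c5ccccc5)(c5ccccc5)Oc34)C[C@H](C(=O)O[C@@H]3C[C@H](C)CC[C@H]3C(C)C)[C@H]2C(=O)O[C@@H]2C[C@H](C)CC[C@H]2C(C)C)ccc1OCc1ccccc1
F2 | step 7 | di-(−)-menthyl (1S,2R,3S)-1-[4-(benzyloxy)-3-methoxyphenyl]-6-methoxy-7,8-(diphenylmethylenedioxy)-1,2,3,4-tetrahydronaphthalene-2,3-dicarboxylate | COc1cc([C@H]2c3c(cc(OC)c4OC(c5ccccc5)(c5ccccc5)Oc34)C[C@H](C(=O)O[C@@H]3C[C@H](C)CC[C@H]3C(C)C)[C@@H]2C(=O)O[C@@H]2C[C@H](C)CC[C@H]2C(C)C)ccc1OCc1ccccc1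
F3 | step 7 | di-(+)-menthyl fumarate, bis[(1S,2R,5S)-5-methyl-2-(propan-2-yl)cyclohexyl] (2E)-but-2-enedioate | CC(C)[C@H]1CC[C@H](C)C[C@@H]1OC(=O)/C=C/C(=O)O[C@H]1C[C@@H](C)CC[C@@H]1C(C)C
F4 | step 7 | di-(+)-menthyl (1S,2R,3R)-1-[4-(benzyloxy)-3-methoxyphenyl]-6-methoxy-7,8-(diphenylmethylenedioxy)-1,2,3,4-tetrahydronaphthalene-2,3-dicarboxylate | COc1cc([C@H]2c3c(cc(OC)c4OC(c5ccccc5)(c5ccccc5)Oc34)C[C@@H](C(=O)O[C@H]3C[C@@H](C)CC[C@@H]3C(C)C)[C@@H]2C(=O)O[C@H]2C[C@@H](C)CC[C@@H]2C(C)C)ccc1OCc1ccccc1
F5 | step 2 | 2-(7-methoxy-2,2-diphenyl-1,3-benzodioxol-4-yl)-1,3-dimethylimidazolidine | COc1ccc(C2N(C)CCN2C)c2OC(c3ccccc3)(c3ccccc3)Oc12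
F6 | step 2 | 2-(5-lithio-7-methoxy-2,2-diphenyl-1,3-benzodioxol-4-yl)-1,3-dimethylimidazolidine | COc1cc([Li])c(C2N(C)CCN2C)c2OC(c3ccccc3)(c3ccccc3)Oc12
F7 | step 2 | 2-(5-iodo-7-methoxy-2,2-diphenyl-1,3-benzodioxol-4-yl)-1,3-dimethylimidazolidine | COc1cc(I)c(C2N(C)CCN2C)c2OC(c3ccccc3)(c3ccccc3)Oc12
F8 | step 3 | 4-(1,3-dioxolan-2-yl)-5-iodo-7-methoxy-2,2-diphenyl-1,3-benzodioxole | COc1cc(I)c(C2OCCO2)c2OC(c3ccccc3)(c3ccccc3)Oc12
F9 | step 3 | 4-(1,3-dioxolan-2-yl)-7-methoxy-2,2-diphenyl-5-[(trimethylsilyl)methyl]-1,3-benzodioxole | COc1cc(C[Si](C)(C)C)c(C2OCCO2)c2OC(c3ccccc3)(c3ccccc3)Oc12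
F0 | step 6 | none | none
F10 | step 9 | {(1S,2R,3R)-1-(4-hydroxy-3-methoxyphenyl)-6-methoxy-7,8-(diphenylmethylenedioxy)-1,2,3,4-tetrahydronaphthalene-2,3-diyl}dimethanol | COc1cc([C@H]2c3c(cc(OC)c4OC(c5ccccc5)(c5ccccc5)Oc34)C[C@@H](CO)[C@@H]2CO)ccc1O
A1 | alternative 1 | anti-pentane-2,4-diyl mixed diester of (E)-4-hydroxy-3-methoxy-5-(pivaloyloxy)cinnamic acid and (E)-4-hydroxy-3-methoxycinnamic acid (single enantiomer; the SMILES of A1 and A2 omit the configuration of the tether) | COc1cc(/C=C/C(=O)OC(C)CC(C)OC(=O)/C=C/c2ccc(O)c(OC)c2)cc(OC(=O)C(C)(C)C)c1O
A2 | alternative 1 | anti-pentane-2,4-diyl-tethered 1-(4-hydroxy-3-methoxyphenyl)-7-hydroxy-6-methoxy-8-(pivaloyloxy)-1,2-dihydronaphthalene-2,3-dicarboxylate (nine-membered dilactone, target configuration at C1 and C2) | COc1cc([C@H]2c3c(cc(OC)c(O)c3OC(=O)C(C)(C)C)C=C4C(=O)OC(C)CC(C)OC(=O)[C@H]24)ccc1O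
A3 | alternative 2 | 4-{3,4-bis(benzyloxy)-2-[hydroxy(4-hydroxy-3-methoxyphenyl)methyl]-5-methoxyphenyl}-3-[(tert-butyldimethylsilyloxy)methyl]butanal (single configuration at C3, benzhydrol centre undefined) | COc1cc(C(O)c2c(C[C@@H](CO[Si](C)(C)C(C)(C)C)CC=O)cc(OC)c(OCc3ccccc3)c2OCc2ccccc2)ccc1O
A4 | alternative 2 | 7,8-bis(benzyloxy)-3-[(tert-butyldimethylsilyloxy)methyl]-1-(4-hydroxy-3-methoxyphenyl)-6-methoxy-1,2,3,4-tetrahydronaphthalene-2-carbaldehyde (target configuration at C1, C2 and C3) | COc1cc([C@H]2c3c(cc(OC)c(OCc4ccccc4)c3OCc3ccccc3)C[C@@H](CO[Si](C)(C)C(C)(C)C)[C@@H]2C=O)ccc1O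
A5 | alternative 3 | dimethyl 2-{[2-(benzyloxy)-3-hydroxy-4-methoxyphenyl][3-methoxy-4-(tosyloxy)phenyl]methyl}-3-methylidenebutanedioate (C1 and C2 drawn as required for the target) | COc1cc([C@@H](c2ccc(OC)c(O)c2OCc2ccccc2)[C@@H](C(=O)OC)C(=C)C(=O)OC)ccc1OS(=O)(=O)c1ccc(C)cc1
A6 | alternative 3 | dimethyl 8-(benzyloxy)-7-hydroxy-6-methoxy-1-[3-methoxy-4-(tosyloxy)phenyl]-1,2,3,4-tetrahydronaphthalene-2,3-dicarboxylate (all-trans) | COc1cc([C@H]2c3c(cc(OC)c(O)c3OCc3ccccc3)C[C@@H](C(=O)OC)[C@@H]2C(=O)OC)ccc1OS(=O)(=O)c1ccc(C)cc1
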